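**Retrosynthetic overview** (rings A–F are read left to right in the target SMILES)
- The target is a linear hexamer A–O–B–O–C–O–D–O–E–O–F. It consists of three copies of one dimer unit (2,4,6-trioxyphenyl–O–3,4,5-trioxyphenyl: A–B, C–D, E–F). The last step is a global O-demethylation.
- The key disconnections are the two inter-unit ethers B–O–C and D–O–E. Each joins the carbon ortho to the aryloxy group of a trimethoxyphenoxy ring to the para-phenol of the next unit. Both are made by a new copper-mediated oxidative aryloxylation of one storable arylzinc pivalate, which is prepared once from the silylated dimer and used twice.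
- The intra-unit ether (A–O–B, C–O–D and E–O–F are the same bond) comes from a Chan–Lam coupling of syringaldehyde with 3,4,5-trimethoxyphenylboronic acid. The aldehyde is then converted to OH by Baeyer–Villiger oxidation.
- No ring is built, because all six benzene rings are bought. Order of joining: the E–F unit first, then the C–D unit onto E, then the A–B unit onto C.

Assumption 1: the target has no stereocentre and its diaryl ether axes rotate freely, so it is achiral and "single enantiomer" needs no stereocontrol.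
Assumption 2: the mixed aryloxyboron bromides formed in step 9 are not a single compound and are destroyed in the quench, so they get no number.
Assumption 3: the solid arylzinc pivalate of step 4 is written in its simplest form, ArZnOPiv. The lithium pivalate formed beside it stays in the solid as an inert salt.

**Step 1**
Reactants: 1 syringaldehyde (4-hydroxy-3,5-dimethoxybenzaldehyde); 2 3,4,5-trimethoxyphenylboronic acid
Product: 3 3,5-dimethoxy-4-(3,4,5-trimethoxyphenoxy)benzaldehyde
Conditions: 2 (2 equiv), Cu(OAc)2 (1 equiv, turned over by O2), pyridine, 4 Å MS, CH2Cl2, O2 (1 atm), rt, 48 h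
Reagents that add atoms: none
Why: Chan–Lam O-arylation couples a 2,6-disubstituted phenol with an ortho-unsubstituted arylboronic acid at room temperature by C–O reductive elimination from aryl–Cu(III)–aryloxide, and the para-CHO protects the phenol from oxidation by Cu(II)/O2.

**Step 2**
Reactants: 3 3,5-dimethoxy-4-(3,4,5-trimethoxyphenoxy)benzaldehyde
Product: 5 3,5-dimethoxy-4-(3,4,5-trimethoxyphenoxy)phenol, via aryl formate 4 (not isolated)
Conditions: mCPBA, CH2Cl2, 0 °C → rt; aq NaHCO3 wash; crude, K2CO3 (10 mol %), MeOH, rt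
Reagents that add atoms: mCPBA, OOC(=O)c1cccc(Cl)c1
Why: In this Baeyer–Villiger (Dakin-type) oxidation the electron-rich p-aryloxy aryl group migrates in the Criegee adduct to give formate 4, which is then transesterified by methanol, as is routine for 3,4,5-trialkoxybenzaldehydes.

**Step 3**
Reactants: 5 3,5-dimethoxy-4-(3,4,5-trimethoxyphenoxy)phenol (part of the batch)
Product: 6 [3,5-dimethoxy-4-(3,4,5-trimethoxyphenoxy)phenoxy]triisopropylsilane
Conditions: TIPSCl, imidazole, DMF, rt
Reagents that add atoms: TIPSCl, CC(C)[Si](Cl)(C(C)C)C(C)C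
Why: Imidazole-promoted O-silylation masks the acidic OH, and the bulky, non-coordinating OTIPS group shields both flanking C–H bonds of that ring from the lithiation in step 4.

**Step 4**
Reactants: 6 [3,5-dimethoxy-4-(3,4,5-trimethoxyphenoxy)phenoxy]triisopropylsilane
Product: 8 {6-[2,6-dimethoxy-4-(triisopropylsilyloxy)phenoxy]-2,3,4-trimethoxyphenyl}zinc pivalate, via aryllithium 7 (not isolated)
Conditions: n-BuLi (1.0 equiv), THF, 0 °C, 2 h; Zn(OPiv)2 (1.1 equiv), 0 °C → rt; solvent removed in vacuo; solid kept under Ar at −20 °C, titre by iodolysis (one batch sized for steps 5 and 7)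
Reagents that add atoms: zinc pivalate, CC(C)(C)C(=O)[O-].CC(C)(C)C(=O)[O-].[Zn+2]
Why: Directed ortho-lithiation removes the only unshielded, doubly O-flanked proton of 6 (C2–H of the trimethoxyphenoxy ring, homotopic with C6–H), and Li→Zn transmetalation with zinc pivalate gives a solid arylzinc pivalate of the known storable type, so a single batch serves both couplings.

**Step 5**
Reactants: 8 {6-[2,6-dimethoxy-4-(triisopropylsilyloxy)phenoxy]-2,3,4-trimethoxyphenyl}zinc pivalate; 5 3,5-dimethoxy-4-(3,4,5-trimethoxyphenoxy)phenol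
Product: 12 triisopropyl[3,5-dimethoxy-4-(3,4,5-trimethoxy-2-{3,5-dimethoxy-4-(3,4,5-trimethoxyphenoxy)phenoxy}phenoxy)phenoxy]silane (tetramer TIPS ether), via lithium aryloxide 9 (not isolated), via copper(I) aryloxide 10 (not isolated), via aryl(aryloxo)cuprate 11 (not isolated)
Conditions: 5, n-BuLi (1.0 equiv), THF, −78 °C; CuCl·2LiCl (1.0 equiv), −50 °C, 20 min; 8 (1.3 equiv) in THF, −50 °C, 30 min; chloranil, −78 → −20 °C; aq NH4Cl/NH3
Reagents that add atoms: none
Why: Proposed new method: copper-mediated oxidative aryloxylation of an arylzinc pivalate (a formal aryl–Zn/O–H coupling), in which aryloxide 9 is first placed on copper as 10 so that every copper centre carries its oxygen ligand before any aryl group arrives (which disfavours diarylcuprates and biaryl homocoupling), the non-basic zinc reagent 8 then hands its aryl group to copper, chloride passing to zinc, to give heterocuprate 11 without metal/H scrambling on the partner, and two-electron oxidation by chloranil gives an aryl–Cu(III)–aryloxide whose C–O reductive elimination (the product-forming event of Chan–Lam coupling, favoured by the two ortho substituents) forms the D–O–E ether; the closest known reaction types are the oxidative amination of amidocuprates made from arylmagnesium or arylzinc reagents and Chan–Lam O-arylation, but an aryloxide has not been used as the heteroatom ligand in such an oxidative cuprate coupling.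

**Step 6**
Reactants: 12 tetramer TIPS ether
Product: 13 3,5-dimethoxy-4-(3,4,5-trimethoxy-2-{3,5-dimethoxy-4-(3,4,5-trimethoxyphenoxy)phenoxy}phenoxy)phenol (tetramer phenol)
Conditions: TBAF, AcOH, THF, 0 °C
Reagents that add atoms: none
Why: Fluoride-driven desilylation (Si–F bond strength) frees the ring-C phenol, AcOH keeps the electron-rich phenoxide protonated, and the methyl and diaryl ethers are inert.

**Step 7**
Reactants: 8 {6-[2,6-dimethoxy-4-(triisopropylsilyloxy)phenoxy]-2,3,4-trimethoxyphenyl}zinc pivalate (second portion of the step 4 batch); 13 tetramer phenol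
Product: 17 triisopropyl{3,5-dimethoxy-4-[3,4,5-trimethoxy-2-(3,5-dimethoxy-4-{3,4,5-trimethoxy-2-[3,5-dimethoxy-4-(3,4,5-trimethoxyphenoxy)phenoxy]phenoxy}phenoxy)phenoxy]phenoxy}silane (hexamer TIPS ether), via lithium aryloxide 14 (not isolated), via copper(I) aryloxide 15 (not isolated), via aryl(aryloxo)cuprate 16 (not isolated)
Conditions: 13, n-BuLi (1.0 equiv), THF, −78 °C; CuCl·2LiCl (1.0 equiv), −50 °C, 20 min; 8 (1.5 equiv) in THF, −50 °C, 30 min; chloranil, −78 → −20 °C; aq NH4Cl/NH3
Reagents that add atoms: none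
Why: Proposed new method: this is the same oxidative aryloxylation of the arylzinc pivalate as in step 5, since the reacting oxygen of 14 again sits on a ring carbon flanked by two H atoms, so that cupration to 15, aryl transfer from 8 to give 16, chloranil oxidation to aryl–Cu(III)–aryloxide and C–O reductive elimination form the B–O–C ether, with excess cheap 8 protecting the valuable tetramer; the closest known reaction types are the oxidative amination of amidocuprates made from arylzinc reagents and Chan–Lam O-arylation.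

**Step 8**
Reactants: 17 hexamer TIPS ether
Product: 18 3,5-dimethoxy-4-[3,4,5-trimethoxy-2-(3,5-dimethoxy-4-{3,4,5-trimethoxy-2-[3,5-dimethoxy-4-(3,4,5-trimethoxyphenoxy)phenoxy]phenoxy}phenoxy)phenoxy]phenol (hexamer phenol)
Conditions: TBAF, AcOH, THF, 0 °C
Reagents that add atoms: none
Why: This is the same buffered fluoride desilylation as in step 6, and only the Si–O bond reacts.

**Step 9**
Reactants: 18 hexamer phenol
Product: 19 target CNP0218077.0, 2-{2-[4-(2-{4-(3,4,5-trihydroxyphenoxy)-3,5-dihydroxyphenoxy}-3,4,5-trihydroxyphenoxy)-3,5-dihydroxyphenoxy]-3,4,5-trihydroxyphenoxy}benzene-1,3,5-triol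
Conditions: BBr3 (40 equiv), CH2Cl2, −78 °C → rt, 24 h, Ar; MeOH, 0 °C, co-evaporation; Sephadex LH-20 (degassed MeOH)
Reagents that add atoms: none
Why: In BBr3 aryl methyl ether cleavage, bromide attacks the sp3 methyl carbon of each boron-complexed ether by SN2, so all 15 OMe groups fall while the five diaryl ether bonds, which have no sp3 carbon, survive.

**Compound list**
1 | syringaldehyde (4-hydroxy-3,5-dimethoxybenzaldehyde) | O=Cc1cc(OC)c(O)c(OC)c1 | starting material
2 | 3,4,5-trimethoxyphenylboronic acid | OB(O)c1cc(OC)c(OC)c(OC)c1 | starting material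
3 | 3,5-dimethoxy-4-(3,4,5-trimethoxyphenoxy)benzaldehyde | O=Cc1cc(OC)c(Oc2cc(OC)c(OC)c(OC)c2)c(OC)c1 | intermediate
4 | 3,5-dimethoxy-4-(3,4,5-trimethoxyphenoxy)phenyl formate | O=COc1cc(OC)c(Oc2cc(OC)c(OC)c(OC)c2)c(OC)c1 | intermediate
5 | 3,5-dimethoxy-4-(3,4,5-trimethoxyphenoxy)phenol | Oc1cc(OC)c(Oc2cc(OC)c(OC)c(OC)c2)c(OC)c1 | intermediate
6 | [3,5-dimethoxy-4-(3,4,5-trimethoxyphenoxy)phenoxy]triisopropylsilane | CC(C)[Si](Oc1cc(OC)c(Oc2cc(OC)c(OC)c(OC)c2)c(OC)c1)(C(C)C)C(C)C | intermediate
7 | {6-[2,6-dimethoxy-4-(triisopropylsilyloxy)phenoxy]-2,3,4-trimethoxyphenyl}lithium | [Li]c1c(OC)c(OC)c(OC)cc1Oc1c(OC)cc(O[Si](C(C)C)(C(C)C)C(C)C)cc1OC | intermediate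
8 | {6-[2,6-dimethoxy-4-(triisopropylsilyloxy)phenoxy]-2,3,4-trimethoxyphenyl}zinc pivalate | CC(C)(C)C(=O)O[Zn]c1c(OC)c(OC)c(OC)cc1Oc1c(OC)cc(O[Si](C(C)C)(C(C)C)C(C)C)cc1OC | intermediate
9 | lithium 3,5-dimethoxy-4-(3,4,5-trimethoxyphenoxy)phenoxide | [Li+].[O-]c1cc(OC)c(Oc2cc(OC)c(OC)c(OC)c2)c(OC)c1 | intermediate
10 | copper(I) 3,5-dimethoxy-4-(3,4,5-trimethoxyphenoxy)phenoxide | [Cu]Oc1cc(OC)c(Oc2cc(OC)c(OC)c(OC)c2)c(OC)c1 | intermediate
11 | lithium aryl(aryloxo)cuprate(I) from 8 and 10 (Cu carries the aryl of 8 through C and the aryloxide of 10 through O) | [Li+].COc1cc(O[Cu-]c2c(OC)c(OC)c(OC)cc2Oc2c(OC)cc(O[Si](C(C)C)(C(C)C)C(C)C)cc2OC)cc(OC)c1Oc1cc(OC)c(OC)c(OC)c1 | intermediate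
12 | tetramer TIPS ether, triisopropyl[3,5-dimethoxy-4-(3,4,5-trimethoxy-2-{3,5-dimethoxy-4-(3,4,5-trimethoxyphenoxy)phenoxy}phenoxy)phenoxy]silane | CC(C)[Si](Oc1cc(OC)c(Oc2cc(OC)c(OC)c(OC)c2Oc2cc(OC)c(Oc3cc(OC)c(OC)c(OC)c3)c(OC)c2)c(OC)c1)(C(C)C)C(C)C | intermediate
13 | tetramer phenol, 3,5-dimethoxy-4-(3,4,5-trimethoxy-2-{3,5-dimethoxy-4-(3,4,5-trimethoxyphenoxy)phenoxy}phenoxy)phenol | Oc1cc(OC)c(Oc2cc(OC)c(OC)c(OC)c2Oc2cc(OC)c(Oc3cc(OC)c(OC)c(OC)c3)c(OC)c2)c(OC)c1 | intermediate
14 | lithium phenoxide of 13 | [Li+].[O-]c1cc(OC)c(Oc2cc(OC)c(OC)c(OC)c2Oc2cc(OC)c(Oc3cc(OC)c(OC)c(OC)c3)c(OC)c2)c(OC)c1 | intermediate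
15 | copper(I) phenoxide of 13 | [Cu]Oc1cc(OC)c(Oc2cc(OC)c(OC)c(OC)c2Oc2cc(OC)c(Oc3cc(OC)c(OC)c(OC)c3)c(OC)c2)c(OC)c1 | intermediate
16 | lithium aryl(aryloxo)cuprate(I) from 8 and 15 | [Li+].COc1cc(O[Cu-]c2c(OC)c(OC)c(OC)cc2Oc2c(OC)cc(O[Si](C(C)C)(C(C)C)C(C)C)cc2OC)cc(OC)c1Oc1cc(OC)c(OC)c(OC)c1Oc1cc(OC)c(Oc2cc(OC)c(OC)c(OC)c2)c(OC)c1 | intermediate
17 | hexamer TIPS ether (O-triisopropylsilyl derivative of 18) | CC(C)[Si](Oc1cc(OC)c(Oc2cc(OC)c(OC)c(OC)c2Oc2cc(OC)c(Oc3cc(OC)c(OC)c(OC)c3Oc3cc(OC)c(Oc4cc(OC)c(OC)c(OC)c4)c(OC)c3)c(OC)c2)c(OC)c1)(C(C)C)C(C)C | intermediate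
18 | hexamer phenol (pentadeca-O-methyl target, free OH para on ring A) | Oc1cc(OC)c(Oc2cc(OC)c(OC)c(OC)c2Oc2cc(OC)c(Oc3cc(OC)c(OC)c(OC)c3Oc3cc(OC)c(Oc4cc(OC)c(OC)c(OC)c4)c(OC)c3)c(OC)c2)c(OC)c1 | intermediate
19 | CNP0218077.0 (achiral, C36H26O21) | Oc1cc(O)c(Oc2cc(O)c(O)c(O)c2Oc2cc(O)c(Oc3cc(O)c(O)c(O)c3Oc3cc(O)c(Oc4cc(O)c(O)c(O)c4)c(O)c3)c(O)c2)c(O)c1 | target

**Total step count:** 9. **Longest linear sequence:** 9 (steps 1 to 9; zinc reagent 8 is made once in step 4 and used in steps 5 and 7).

**Three steps most likely to fail**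

(a) Step 5, the proposed new reaction.
- Risks: the aryloxide may shift from copper to the oxophilic zinc, leaving a bare arylcopper that homocouples to a biaryl. Chloranil may oxidise the aryloxide by an outer-sphere path. Protodemetalation may return 6.
- The fallback uses known chemistry, sets out from 3 and comes back at 13. NBS (1.0 equiv, MeCN, 0 °C) brominates only the tetra-oxygenated ring of 3, because the other ring is deactivated by CHO. This gives 4-(2-bromo-3,4,5-trimethoxyphenoxy)-3,5-dimethoxybenzaldehyde F1.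
- A ligand-accelerated Ullmann ether synthesis of F1 with 5 follows (CuI 20 mol %, N,N-dimethylglycine, Cs2CO3, dioxane, 100 °C). Dioxane is chosen because a non-polar medium keeps SNAr exchange at the aldehyde-activated ether carbon slow. The product is the tetramer aldehyde F2.
- mCPBA Baeyer–Villiger oxidation gives the tetramer formate F3, and methanolysis with catalytic K2CO3 gives 13. Step 6 then drops out. Steps 3 and 4 are needed only if step 7 is still run as planned.

(b) Step 7, the new reaction on the large partner.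
- Risks: the same as in step 5, plus aggregation or poor solubility of 14 and 15 at low temperature and loss of the valuable tetramer.
- The fallback uses known chemistry, sets out from 13 and comes back at 18. The bromo aldehyde F1 (made from 3 with NBS as above) and 13 are joined by the same Cu-catalysed Ullmann ether synthesis to give the hexamer aldehyde F4.
- mCPBA converts F4 into the hexamer formate F5, and catalytic K2CO3/MeOH releases 18. Step 8 then drops out.

(c) Step 9, the 15-fold demethylation.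
- Risks: partly cleaved borates precipitate and stop reacting, boron residues are hard to remove, and the free polyphenol is air-sensitive during purification.
- The fallback sets out from 18 and comes back at 19. It is a capture-and-release route instead of direct isolation. Compound 18 is dealkylated in a homogeneous pyridinium chloride melt (190 °C, Ar), where chloride attacks the protonated ethers by SN2.
- The unpurified polyphenol is peracetylated at once (Ac2O, pyridine, rt) to the hexadecaacetate F6. This compound is stable, soluble in organic solvents and can be chromatographed on silica, so under-cleaved material can be separated and recycled.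
- Acid-catalysed transesterification (TsOH 5 mol %, degassed MeOH, 50 °C, Ar) leaves only volatile by-products and gives 19.

**Further compounds**
F1 | step 5 | 4-(2-bromo-3,4,5-trimethoxyphenoxy)-3,5-dimethoxybenzaldehyde | O=Cc1cc(OC)c(Oc2cc(OC)c(OC)c(OC)c2Br)c(OC)c1
F2 | step 5 | tetramer aldehyde, 3,5-dimethoxy-4-(3,4,5-trimethoxy-2-{3,5-dimethoxy-4-(3,4,5-trimethoxyphenoxy)phenoxy}phenoxy)benzaldehyde | O=Cc1cc(OC)c(Oc2cc(OC)c(OC)c(OC)c2Oc2cc(OC)c(Oc3cc(OC)c(OC)c(OC)c3)c(OC)c2)c(OC)c1
F3 | step 5 | tetramer formate (O-formyl derivative of 13) | O=COc1cc(OC)c(Oc2cc(OC)c(OC)c(OC)c2Oc2cc(OC)c(Oc3cc(OC)c(OC)c(OC)c3)c(OC)c2)c(OC)c1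
F4 | step 7 | hexamer aldehyde (18 with CHO in place of the ring-A OH) | O=Cc1cc(OC)c(Oc2cc(OC)c(OC)c(OC)c2Oc2cc(OC)c(Oc3cc(OC)c(OC)c(OC)c3Oc3cc(OC)c(Oc4cc(OC)c(OC)c(OC)c4)c(OC)c3)c(OC)c2)c(OC)c1
F5 | step 7 | hexamer formate (O-formyl derivative of 18) | O=COc1cc(OC)c(Oc2cc(OC)c(OC)c(OC)c2Oc2cc(OC)c(Oc3cc(OC)c(OC)c(OC)c3Oc3cc(OC)c(Oc4cc(OC)c(OC)c(OC)c4)c(OC)c3)c(OC)c2)c(OC)c1
F6 | step 9 | hexadecaacetate of 19 | CC(=O)Oc1cc(OC(C)=O)c(Oc2cc(OC(C)=O)c(OC(C)=O)c(OC(C)=O)c2Oc2cc(OC(C)=O)c(Oc3cc(OC(C)=O)c(OC(C)=O)c(OC(C)=O)c3Oc3cc(OC(C)=O)c(Oc4cc(OC(C)=O)c(OC(C)=O)c(OC(C)=O)c4)c(OC(C)=O)c3)c(OC(C)=O)c2)c(OC(C)=O)c1
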